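Remark on the chemistry: the dihydrobenzofuran 22 is formed as a racemate with an achiral catalyst. Its SMILES shows one enantiomer of the cis isomer. Both stereocentres are removed in step 16, so any trans isomer converges and no absolute control is planned.

## The problem

The target is an achiral 2-aryl-1-benzofuran-3-carbaldehyde: a furan fused to a benzene ring (ring A) and bonded at C2 to a second benzene ring (ring B). Ring A is pentasubstituted, with O1, C3a, a free hydroxyl at C4, a 3-hydroxy-3-methylbutyl chain at C5 and a methoxyl at C6. Three phloroglucinol-type oxygens therefore have to be told apart, and the chain has to sit between the C4 and C6 oxygens and nowhere else. The target has no stereocentre; the two that appear at C2 and C3 during ring closure control nothing and are erased again. The fragile parts are the C3 aldehyde (peri to the C4 hydroxyl), the two phenols on electron-rich rings and the tertiary alcohol, which under acid would eliminate or close a chroman onto the C4 oxygen, and the 2,4-dioxygenated benzyl ether used to bring in ring B is itself labile to acid and to oxidants. The feature that invites a carbenoid ring closure is that C2 carries both O1 and ring B, so a ring B benzyl ether on O1 offers a doubly activated C–H bond five atoms away from a C3 carbene that ring A and an ester stabilise. That ester is the latent C3 formyl group.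

## Retrosynthesis

**Silyl ethers and the C3 oxidation level (26 from 25, 24, 23).** The last cuts are three O–Si bonds of 25, then a change of oxidation level at C3 through alcohol 24 back to ester 23. An ester is preferred to a formyl group at C3 because a carbenoid needs a robust acceptor. Reduction followed by reoxidation is preferred to a partial reduction, which is unreliable for a benzofuran-3-carboxylate. The forward steps must leave aryl silyl ethers and the masked tertiary alcohol alone until fluoride is applied.

**C2=C3 unsaturation (23 from 22).** Removing the furan double bond gives the cis-dihydrobenzofuran 22. This costs one dehydrogenation but opens the way to a C(sp3)–C(sp3) bond construction. The forward step only needs hydride abstraction at C2, which O1 and ring B both favour.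

**C2–C3 bond, the key cut (22 from 21).** Cutting C2–C3 leads to aryldiazoacetate 21. Two neighbouring cuts were weighed against it. Cutting O1–C2 would need an unstable 2-aryl-1,3-dicarbonyl precursor. Cutting C2–C1' would need a complete 3-functionalised benzofuran and a separate biaryl coupling. The C2–C3 cut reduces ring B to a benzyl ether and C3 to the alpha carbon of an arylacetate, so the furan ring and the aryl attachment arise in one step. The forward reaction must insert into the O1 methylene only.

**Diazo group and chain oxygen (21 from 20, 19, 18).** The diazo group comes from ester 20 by diazo transfer. The triethylsilyl ether of 20 comes from tertiary alcohol 19, and that alcohol from the prenyl group of 18 by Markovnikov hydration. Hydration is placed after the aldehyde has gone and before the carbenoid, so neither an aldehyde nor a free O–H meets a radical or a carbene. The hydration must be acid-free.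

**Carboxyl carbon of the acetate (18 from 17, 15, 13, 12).** The ester carbon is removed to give aldehyde 12, whose formyl carbon is the future C3. The forward homologation runs through styrene 13, alcohol 15 and acid 17. This path was chosen over enol ether hydrolysis because every step is basic or neutral, and the ring B benzyl ether would not survive the acid that hydrolysis needs.

**O1–CH2 ether bond (12 from 8 and 11).** Cutting the benzylic C–O bond gives phenol 8 and benzyl alcohol 11, made in two steps from aldehyde 9 through 10. Only one phenol is free in 8, so no selectivity is asked of the etherification beyond tolerance of a chelated, hindered hydroxyl.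

**C5–chain bond (8 from 5 through 6 and 7).** The aryl–prenyl bond is cut so that the prenyl group returns to the oxygen para to it, giving ether 5. In the forward direction the tandem Claisen–Cope shift places the chain at the future C5 and frees exactly the hydroxyl that becomes O1. The other ortho oxygen stays silylated, so the rearrangement solves chain placement and oxygen differentiation together. Direct C-prenylation or halogenation of a phloroglucinol core would solve neither.

**Oxygen differentiation (5 from 4, 2, 1 and 3).** Ether 5 is taken back through phenol 4 and diol 2 to 2,4,6-trihydroxybenzaldehyde 1 and prenyl bromide 3. The forward order uses the innate reactivity order: para hydroxyl first, then the free ortho hydroxyl, then the chelated one. The formyl group that enforces this order is also the future C3.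

## Roads not taken

Alternative 1: Here ring A is finished late by cutting the C4–O and C5–C bonds. Fluoride would convert the ortho-silyl aryl triflate A1 into the strained aryne A2. A2 would take up N,N-dimethylformamide across the triple bond and, after hydrolysis, give the 4-hydroxy-5-formyl benzofuran A3. The merit is real: two adjacent substituents enter in one step, and the C6 methoxyl should steer the oxygen to C4. The weak points lie around the key step. A1 is a complete 2-arylbenzofuran-3-carboxylate with contiguous silyl and triflate groups, so the ring A substitution problem is moved, not removed. The formyl group of A3 must then be extended by three carbons to a tertiary alcohol with organometallic and hydride reagents while a C3 ester sits beside it. After that the ester must still be turned into the C3 aldehyde, and a benzyl ether must be removed in the presence of that aldehyde. This road is the more elegant in its decoration of ring A and needs no thermal rearrangement. The chosen plan sets against it that the chain is settled early and that only one carbonyl ever has to be adjusted.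

Alternative 2: This road cuts the C2–C1' biaryl bond. Pd(OAc)2 with Ag2CO3 would couple the C2–H of the aryl ester A4 with the ortho C–H of its phenoxy ring and close the six-membered lactone of coumestan A5. Its strengths are that neither partner needs prefunctionalisation, that the tether fixes where the bond forms, and that ring B derives from a simple phenol. It also needs no diazo compound and no one-carbon homologation, and in these respects it is better than the chosen plan. Its costs are several. A4 already contains a 3-carboxylated benzofuran with the complete ring A, which needs its own furan synthesis. The coupling runs hot with a silver oxidant on electron-rich rings and a free tertiary alcohol. Afterwards the lactone has to be opened reductively, the freed phenol methylated, the carbinol reoxidised and two benzyl ethers hydrogenolysed beside an aldehyde and the furan double bond. The chosen plan sets against it a ring closure at room temperature under neutral conditions that makes the furan and attaches ring B at once, and silyl groups that fall to fluoride without touching the aldehyde.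

Alternative 3: This road cuts the C3–C3a and C3–CHO bonds and O1–C2. HBF4·OEt2 would join diazoketone A6 to salicylaldehyde A7 with loss of nitrogen and a 1,2-shift of ring A. The acid would then close the furan by dehydration to give the 3-formylbenzofuran A8. It is clearly the shortest: the aldehyde arrives at its final oxidation level, and homologation, dehydrogenation and redox adjustment all disappear. It would save about eight steps over the chosen plan. The doubts are mechanistic. The aryl shift must beat the hydride shift, which would divert the material into a six-membered pyranone closure. The aldehyde of A7 is chelated, donor-deactivated and flanked by two ortho substituents. A diazoketone is a weaker nucleophile than a diazoacetate. The strong acid also meets a tertiary acetate prone to ionisation, and benzyl ethers must later be cleaved beside the aldehyde. The chosen plan is longer but sets against this a ring closure whose site selectivity is fixed by the substrate, and neutral conditions for the acid-labile carbinol.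

Key step: step 15

## Route

Step 1
Reactants: 1 2,4,6-trihydroxybenzaldehyde
Product: 2 2,6-dihydroxy-4-methoxybenzaldehyde
Conditions: Me2SO4 (1.0 equiv), K2CO3 (1.0 equiv), acetone, 0 °C to rt
Reagents that add atoms: dimethyl sulfate, COS(=O)(=O)OC
Why: Williamson O-methylation; the 4-hydroxyl is the most acidic and the only one not held in a hydrogen bond to the formyl oxygen, so one equivalent of base and alkylating agent should methylate it first, as is usual for phloroglucinol aldehydes and ketones.

Step 2
Reactants: 2 2,6-dihydroxy-4-methoxybenzaldehyde; 3 1-bromo-3-methylbut-2-ene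
Product: 4 2-hydroxy-4-methoxy-6-[(3-methylbut-2-en-1-yl)oxy]benzaldehyde
Conditions: K2CO3, acetone, reflux
Reagents that add atoms: none
Why: Williamson etherification; after the first alkylation the remaining hydroxyl is locked in a hydrogen bond to the formyl group and is far less acidic, which should stop the reaction at the mono-ether.

Step 3
Reactants: 4 2-hydroxy-4-methoxy-6-[(3-methylbut-2-en-1-yl)oxy]benzaldehyde
Product: 5 2-[(tert-butyldimethylsilyl)oxy]-4-methoxy-6-[(3-methylbut-2-en-1-yl)oxy]benzaldehyde
Conditions: t-BuMe2SiOTf, 2,6-lutidine, CH2Cl2, 0 °C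
Reagents that add atoms: tert-butyldimethylsilyl trifluoromethanesulfonate, CC(C)(C)[Si](C)(C)OS(=O)(=O)C(F)(F)F
Why: Silylation of a chelated phenol with a silyl triflate and a hindered pyridine base; the silyl group marks the oxygen that ends as the C4 hydroxyl and offers no C–H bond that a carbenoid could reach later.

Step 4
Reactants: 5 2-[(tert-butyldimethylsilyl)oxy]-4-methoxy-6-[(3-methylbut-2-en-1-yl)oxy]benzaldehyde
Product: 8 2-[(tert-butyldimethylsilyl)oxy]-6-hydroxy-4-methoxy-3-(3-methylbut-2-en-1-yl)benzaldehyde, via ortho-dienone 6 (not isolated), via para-dienone 7 (not isolated)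
Conditions: PhNEt2, 195 °C, argon
Reagents that add atoms: none
Why: Aromatic Claisen rearrangement followed by Cope rearrangement (para-Claisen): the first [3,3] shift puts the inverted allyl unit on the free ortho carbon (6), the second carries it to the para carbon with prenyl connectivity restored (7), and tautomerisation gives 8. This tandem is established for prenyl ethers of chelated ortho-hydroxyaryl carbonyl compounds; the crowded ortho-dienone is expected to undergo the Cope shift faster than it enolises, and the amine solvent buffers the phenol formed.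

Step 5
Reactants: 9 4-hydroxy-2-methoxybenzaldehyde
Product: 10 2-methoxy-4-[(triisopropylsilyl)oxy]benzaldehyde
Conditions: i-Pr3SiCl, imidazole, DMF, rt
Reagents that add atoms: chlorotriisopropylsilane, CC(C)[Si](Cl)(C(C)C)C(C)C
Why: Silylation of an unhindered phenol; the triisopropylsilyl group is chosen because it has to outlast an ylide, perborate and an amidine base later on.

Step 6
Reactants: 10 2-methoxy-4-[(triisopropylsilyl)oxy]benzaldehyde
Product: 11 {2-methoxy-4-[(triisopropylsilyl)oxy]phenyl}methanol
Conditions: NaBH4, MeOH, 0 °C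
Reagents that add atoms: none
Why: Borohydride reduction of an aromatic aldehyde to the benzyl alcohol; the aryl silyl ether is stable for the short time needed at 0 °C.

Step 7
Reactants: 8 2-[(tert-butyldimethylsilyl)oxy]-6-hydroxy-4-methoxy-3-(3-methylbut-2-en-1-yl)benzaldehyde; 11 {2-methoxy-4-[(triisopropylsilyl)oxy]phenyl}methanol
Product: 12 2-[(tert-butyldimethylsilyl)oxy]-4-methoxy-6-({2-methoxy-4-[(triisopropylsilyl)oxy]phenyl}methoxy)-3-(3-methylbut-2-en-1-yl)benzaldehyde
Conditions: PPh3, DIAD, THF, 0 °C to rt
Reagents that add atoms: none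
Why: Mitsunobu etherification of an acidic, chelated phenol with a primary benzylic alcohol; only one phenol is free, so the ether can form only at the future O1, and the neutral conditions spare the acid-labile dialkoxybenzyl unit.

Step 8
Reactants: 12 2-[(tert-butyldimethylsilyl)oxy]-4-methoxy-6-({2-methoxy-4-[(triisopropylsilyl)oxy]phenyl}methoxy)-3-(3-methylbut-2-en-1-yl)benzaldehyde
Product: 13 tert-butyl{2-ethenyl-5-methoxy-3-({2-methoxy-4-[(triisopropylsilyl)oxy]phenyl}methoxy)-6-(3-methylbut-2-en-1-yl)phenoxy}dimethylsilane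
Conditions: Ph3PCH3Br, KN(SiMe3)2, THF, 0 °C to rt
Reagents that add atoms: methyltriphenylphosphonium bromide, C[P+](c1ccccc1)(c1ccccc1)c1ccccc1.[Br-]
Why: Wittig methylenation; the small non-stabilised ylide is reactive enough for a di-ortho-substituted, electron-rich benzaldehyde, and the added carbon becomes the carboxyl carbon.

Step 9
Reactants: 13 tert-butyl{2-ethenyl-5-methoxy-3-({2-methoxy-4-[(triisopropylsilyl)oxy]phenyl}methoxy)-6-(3-methylbut-2-en-1-yl)phenoxy}dimethylsilane
Product: 15 2-[2-[(tert-butyldimethylsilyl)oxy]-4-methoxy-6-({2-methoxy-4-[(triisopropylsilyl)oxy]phenyl}methoxy)-3-(3-methylbut-2-en-1-yl)phenyl]ethan-1-ol, via B-alkylborane 14 (not isolated)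
Conditions: 9-BBN, THF, 0 °C to rt; then NaBO3·4H2O, H2O, rt
Reagents that add atoms: 9-borabicyclo[3.3.1]nonane, B1C2CCCC1CCC2 (boron unit of 14); sodium perborate, [Na+].[Na+].O[B-]1(O)OO[B-](O)(O)OO1 (hydroxyl oxygen of 15)
Why: Hydroboration–oxidation; the bulky dialkylborane adds boron to the terminal vinyl carbon (anti-Markovnikov) and is far slower with the trisubstituted prenyl double bond, and perborate oxidises the C–B bond without strong base, which spares the aryl silyl ethers.

Step 10
Reactants: 15 2-[2-[(tert-butyldimethylsilyl)oxy]-4-methoxy-6-({2-methoxy-4-[(triisopropylsilyl)oxy]phenyl}methoxy)-3-(3-methylbut-2-en-1-yl)phenyl]ethan-1-ol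
Product: 17 [2-[(tert-butyldimethylsilyl)oxy]-4-methoxy-6-({2-methoxy-4-[(triisopropylsilyl)oxy]phenyl}methoxy)-3-(3-methylbut-2-en-1-yl)phenyl]acetic acid, via arylacetaldehyde 16 (not isolated)
Conditions: TEMPO (cat.), PhI(OAc)2, MeCN/H2O, rt
Reagents that add atoms: water, O
Why: Nitroxyl-catalysed oxidation of a primary alcohol through the aldehyde and its hydrate to the carboxylic acid with PhI(OAc)2 as terminal oxidant; the medium stays close to neutral, so the benzyl ether and the silyl ethers are not at risk.

Step 11
Reactants: 17 [2-[(tert-butyldimethylsilyl)oxy]-4-methoxy-6-({2-methoxy-4-[(triisopropylsilyl)oxy]phenyl}methoxy)-3-(3-methylbut-2-en-1-yl)phenyl]acetic acid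
Product: 18 methyl [2-[(tert-butyldimethylsilyl)oxy]-4-methoxy-6-({2-methoxy-4-[(triisopropylsilyl)oxy]phenyl}methoxy)-3-(3-methylbut-2-en-1-yl)phenyl]acetate
Conditions: Me3SiCHN2, MeOH/toluene, 0 °C
Reagents that add atoms: (trimethylsilyl)diazomethane, C[Si](C)(C)C=[N+]=[N-]
Why: Esterification of a carboxylic acid with (trimethylsilyl)diazomethane in methanol; neutral conditions, no base that could attack the aryl silyl ethers.

Step 12
Reactants: 18 methyl [2-[(tert-butyldimethylsilyl)oxy]-4-methoxy-6-({2-methoxy-4-[(triisopropylsilyl)oxy]phenyl}methoxy)-3-(3-methylbut-2-en-1-yl)phenyl]acetate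
Product: 19 methyl [2-[(tert-butyldimethylsilyl)oxy]-3-(3-hydroxy-3-methylbutyl)-4-methoxy-6-({2-methoxy-4-[(triisopropylsilyl)oxy]phenyl}methoxy)phenyl]acetate
Conditions: Co(acac)2 (cat.), PhSiH3, O2 (1 atm), THF, rt
Reagents that add atoms: dioxygen, O=O
Why: Mukaiyama hydration: cobalt-mediated hydrogen-atom transfer to the alkene, capture of the tertiary radical by O2 and reduction of the peroxide by the silane give the Markovnikov tertiary alcohol without acid, so neither the benzyl ether nor the silyl ethers are touched.

Step 13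
Reactants: 19 methyl [2-[(tert-butyldimethylsilyl)oxy]-3-(3-hydroxy-3-methylbutyl)-4-methoxy-6-({2-methoxy-4-[(triisopropylsilyl)oxy]phenyl}methoxy)phenyl]acetate
Product: 20 methyl [2-[(tert-butyldimethylsilyl)oxy]-4-methoxy-6-({2-methoxy-4-[(triisopropylsilyl)oxy]phenyl}methoxy)-3-{3-methyl-3-[(triethylsilyl)oxy]butyl}phenyl]acetate
Conditions: Et3SiOTf, 2,6-lutidine, CH2Cl2, −78 to 0 °C
Reagents that add atoms: triethylsilyl trifluoromethanesulfonate, CC[Si](CC)(CC)OS(=O)(=O)C(F)(F)F
Why: Silylation of a tertiary alcohol with a silyl triflate; this masks the only O–H bond that could intercept the carbenoid in step 15.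

Step 14
Reactants: 20 methyl [2-[(tert-butyldimethylsilyl)oxy]-4-methoxy-6-({2-methoxy-4-[(triisopropylsilyl)oxy]phenyl}methoxy)-3-{3-methyl-3-[(triethylsilyl)oxy]butyl}phenyl]acetate
Product: 21 methyl 2-diazo-2-[2-[(tert-butyldimethylsilyl)oxy]-4-methoxy-6-({2-methoxy-4-[(triisopropylsilyl)oxy]phenyl}methoxy)-3-{3-methyl-3-[(triethylsilyl)oxy]butyl}phenyl]acetate
Conditions: 4-acetamidobenzenesulfonyl azide, DBU, MeCN, 0 °C to rt
Reagents that add atoms: 4-acetamidobenzenesulfonyl azide, CC(=O)Nc1ccc(cc1)S(=O)(=O)N=[N+]=[N-]
Why: Regitz diazo transfer from a sulfonyl azide to the ester enolate formed by the amidine base, the standard entry to aryldiazoacetates; the hindered silyl ethers are expected to tolerate the base in dry acetonitrile.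

Step 15
Reactants: 21 methyl 2-diazo-2-[2-[(tert-butyldimethylsilyl)oxy]-4-methoxy-6-({2-methoxy-4-[(triisopropylsilyl)oxy]phenyl}methoxy)-3-{3-methyl-3-[(triethylsilyl)oxy]butyl}phenyl]acetate
Product: 22 methyl cis-4-[(tert-butyldimethylsilyl)oxy]-6-methoxy-2-{2-methoxy-4-[(triisopropylsilyl)oxy]phenyl}-5-{3-methyl-3-[(triethylsilyl)oxy]butyl}-2,3-dihydro-1-benzofuran-3-carboxylate (racemic; one enantiomer drawn)
Conditions: Rh2(OAc)4 (1 mol %), CH2Cl2 (0.01 M), rt, slow addition of 21
Reagents that add atoms: none
Why: Rh2(OAc)4 expels N2 from 21 and forms an electrophilic dirhodium carbenoid at the future C3, stabilised by ring A as donor and the ester as acceptor. The carbenoid carbon takes the benzylic C–H of the O1 ether through a concerted, asynchronous three-centre transition state with hydride-transfer character, which forms C2–C3 and releases the catalyst. The closest known reaction type is the dirhodium-catalysed intramolecular C–H insertion of aryldiazoacetates into ortho benzyloxy groups, which gives cis-2-aryl-2,3-dihydrobenzofuran-3-carboxylates. The ring closes as a 1,5-insertion in which C3, C3a, C7a, O1 and C2 make the five-membered dihydrofuran. C2 and C3 are both set in this transition state; their relative (cis) configuration is controlled by the substrate geometry, with the aryl group and the ester on the same side, while the achiral catalyst gives a racemate, and no further control is wanted because step 16 removes both centres. The selectivity the step needs is site selectivity, and the O1 methylene is the only C–H activated by both an oxygen and an electron-rich aryl group within reach of a five-membered transition state. The C4 oxygen carries a silyl group whose nearest C–H would need a six-membered transition state at an unactivated methyl carbon, and the tertiary hydroxyl is masked so that no O–H insertion can compete. Slow addition at high dilution should suppress carbene dimerisation.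

Step 16
Reactants: 22 methyl cis-4-[(tert-butyldimethylsilyl)oxy]-6-methoxy-2-{2-methoxy-4-[(triisopropylsilyl)oxy]phenyl}-5-{3-methyl-3-[(triethylsilyl)oxy]butyl}-2,3-dihydro-1-benzofuran-3-carboxylate
Product: 23 methyl 4-[(tert-butyldimethylsilyl)oxy]-6-methoxy-2-{2-methoxy-4-[(triisopropylsilyl)oxy]phenyl}-5-{3-methyl-3-[(triethylsilyl)oxy]butyl}-1-benzofuran-3-carboxylate
Conditions: DDQ, toluene, 80 °C
Reagents that add atoms: none
Why: Quinone dehydrogenation: DDQ abstracts hydride from C2, which is benzylic to the electron-rich ring B and alpha to O1, and loss of the acidic C3 proton gives the aromatic furan; this is the usual way to aromatise 2-aryl-2,3-dihydrobenzofuran-3-carboxylates, and both stereocentres disappear.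

Step 17
Reactants: 23 methyl 4-[(tert-butyldimethylsilyl)oxy]-6-methoxy-2-{2-methoxy-4-[(triisopropylsilyl)oxy]phenyl}-5-{3-methyl-3-[(triethylsilyl)oxy]butyl}-1-benzofuran-3-carboxylate
Product: 24 (4-[(tert-butyldimethylsilyl)oxy]-6-methoxy-2-{2-methoxy-4-[(triisopropylsilyl)oxy]phenyl}-5-{3-methyl-3-[(triethylsilyl)oxy]butyl}-1-benzofuran-3-yl)methanol
Conditions: i-Bu2AlH, CH2Cl2, −78 to 0 °C; aq. KNaC4H4O6
Reagents that add atoms: none
Why: Aluminium hydride reduction of the ester to the primary alcohol; silyl ethers are inert, and full reduction is chosen because stopping at the aldehyde is unreliable for a benzofuran-3-carboxylate.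

Step 18
Reactants: 24 (4-[(tert-butyldimethylsilyl)oxy]-6-methoxy-2-{2-methoxy-4-[(triisopropylsilyl)oxy]phenyl}-5-{3-methyl-3-[(triethylsilyl)oxy]butyl}-1-benzofuran-3-yl)methanol
Product: 25 4-[(tert-butyldimethylsilyl)oxy]-6-methoxy-2-{2-methoxy-4-[(triisopropylsilyl)oxy]phenyl}-5-{3-methyl-3-[(triethylsilyl)oxy]butyl}-1-benzofuran-3-carbaldehyde
Conditions: MnO2, CH2Cl2, rt
Reagents that add atoms: none
Why: Oxidation of a benzylic-type heteroaryl carbinol on activated MnO2; the conditions are neutral, which suits an alcohol that would ionise readily under acid, and the aldehyde is not oxidised further.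

Step 19
Reactants: 25 4-[(tert-butyldimethylsilyl)oxy]-6-methoxy-2-{2-methoxy-4-[(triisopropylsilyl)oxy]phenyl}-5-{3-methyl-3-[(triethylsilyl)oxy]butyl}-1-benzofuran-3-carbaldehyde
Product: 26 4-hydroxy-2-(4-hydroxy-2-methoxyphenyl)-5-(3-hydroxy-3-methylbutyl)-6-methoxy-1-benzofuran-3-carbaldehyde
Conditions: Bu4NF, AcOH, THF, 0 °C to rt
Reagents that add atoms: none
Why: Fluoride-mediated cleavage of the two aryl silyl ethers and the tertiary triethylsilyl ether in one operation; acetic acid buffers the phenoxides so that the aldehyde and the tertiary alcohol do not meet strong base.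

## Compound list

1 | 2,4,6-trihydroxybenzaldehyde | O=Cc1c(O)cc(O)cc1O | starting material
2 | 2,6-dihydroxy-4-methoxybenzaldehyde | COc1cc(O)c(C=O)c(O)c1 | intermediate
3 | 1-bromo-3-methylbut-2-ene | CC(C)=CCBr | starting material
4 | 2-hydroxy-4-methoxy-6-[(3-methylbut-2-en-1-yl)oxy]benzaldehyde | COc1cc(O)c(C=O)c(OCC=C(C)C)c1 | intermediate
5 | 2-[(tert-butyldimethylsilyl)oxy]-4-methoxy-6-[(3-methylbut-2-en-1-yl)oxy]benzaldehyde | COc1cc(OCC=C(C)C)c(C=O)c(O[Si](C)(C)C(C)(C)C)c1 | intermediate
6 | 2-[(tert-butyldimethylsilyl)oxy]-4-methoxy-5-(2-methylbut-3-en-2-yl)-6-oxocyclohexa-1,3-diene-1-carbaldehyde (racemic) | O=CC1=C(O[Si](C)(C)C(C)(C)C)C=C(OC)C(C(C)(C)C=C)C1=O | intermediate (not isolated)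
7 | 2-[(tert-butyldimethylsilyl)oxy]-4-methoxy-3-(3-methylbut-2-en-1-yl)-6-oxocyclohexa-1,4-diene-1-carbaldehyde (racemic) | O=CC1=C(O[Si](C)(C)C(C)(C)C)C(CC=C(C)C)C(OC)=CC1=O | intermediate (not isolated)
8 | 2-[(tert-butyldimethylsilyl)oxy]-6-hydroxy-4-methoxy-3-(3-methylbut-2-en-1-yl)benzaldehyde | COc1cc(O)c(C=O)c(O[Si](C)(C)C(C)(C)C)c1CC=C(C)C | intermediate
9 | 4-hydroxy-2-methoxybenzaldehyde | COc1cc(O)ccc1C=O | starting material
10 | 2-methoxy-4-[(triisopropylsilyl)oxy]benzaldehyde | COc1cc(O[Si](C(C)C)(C(C)C)C(C)C)ccc1C=O | intermediate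
11 | {2-methoxy-4-[(triisopropylsilyl)oxy]phenyl}methanol | COc1cc(O[Si](C(C)C)(C(C)C)C(C)C)ccc1CO | intermediate
12 | 2-[(tert-butyldimethylsilyl)oxy]-4-methoxy-6-({2-methoxy-4-[(triisopropylsilyl)oxy]phenyl}methoxy)-3-(3-methylbut-2-en-1-yl)benzaldehyde | COc1cc(OCc2ccc(O[Si](C(C)C)(C(C)C)C(C)C)cc2OC)c(C=O)c(O[Si](C)(C)C(C)(C)C)c1CC=C(C)C | intermediate
13 | tert-butyl{2-ethenyl-5-methoxy-3-({2-methoxy-4-[(triisopropylsilyl)oxy]phenyl}methoxy)-6-(3-methylbut-2-en-1-yl)phenoxy}dimethylsilane | COc1cc(OCc2ccc(O[Si](C(C)C)(C(C)C)C(C)C)cc2OC)c(C=C)c(O[Si](C)(C)C(C)(C)C)c1CC=C(C)C | intermediate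
14 | 9-{2-[2-[(tert-butyldimethylsilyl)oxy]-4-methoxy-6-({2-methoxy-4-[(triisopropylsilyl)oxy]phenyl}methoxy)-3-(3-methylbut-2-en-1-yl)phenyl]ethyl}-9-borabicyclo[3.3.1]nonane | COc1cc(OCc2ccc(O[Si](C(C)C)(C(C)C)C(C)C)cc2OC)c(CCB2C3CCCC2CCC3)c(O[Si](C)(C)C(C)(C)C)c1CC=C(C)C | intermediate (not isolated)
15 | 2-[2-[(tert-butyldimethylsilyl)oxy]-4-methoxy-6-({2-methoxy-4-[(triisopropylsilyl)oxy]phenyl}methoxy)-3-(3-methylbut-2-en-1-yl)phenyl]ethan-1-ol | COc1cc(OCc2ccc(O[Si](C(C)C)(C(C)C)C(C)C)cc2OC)c(CCO)c(O[Si](C)(C)C(C)(C)C)c1CC=C(C)C | intermediate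
16 | [2-[(tert-butyldimethylsilyl)oxy]-4-methoxy-6-({2-methoxy-4-[(triisopropylsilyl)oxy]phenyl}methoxy)-3-(3-methylbut-2-en-1-yl)phenyl]acetaldehyde | COc1cc(OCc2ccc(O[Si](C(C)C)(C(C)C)C(C)C)cc2OC)c(CC=O)c(O[Si](C)(C)C(C)(C)C)c1CC=C(C)C | intermediate (not isolated)
17 | [2-[(tert-butyldimethylsilyl)oxy]-4-methoxy-6-({2-methoxy-4-[(triisopropylsilyl)oxy]phenyl}methoxy)-3-(3-methylbut-2-en-1-yl)phenyl]acetic acid | COc1cc(OCc2ccc(O[Si](C(C)C)(C(C)C)C(C)C)cc2OC)c(CC(=O)O)c(O[Si](C)(C)C(C)(C)C)c1CC=C(C)C | intermediate
18 | methyl [2-[(tert-butyldimethylsilyl)oxy]-4-methoxy-6-({2-methoxy-4-[(triisopropylsilyl)oxy]phenyl}methoxy)-3-(3-methylbut-2-en-1-yl)phenyl]acetate | COc1cc(OCc2ccc(O[Si](C(C)C)(C(C)C)C(C)C)cc2OC)c(CC(=O)OC)c(O[Si](C)(C)C(C)(C)C)c1CC=C(C)C | intermediate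
19 | methyl [2-[(tert-butyldimethylsilyl)oxy]-3-(3-hydroxy-3-methylbutyl)-4-methoxy-6-({2-methoxy-4-[(triisopropylsilyl)oxy]phenyl}methoxy)phenyl]acetate | COc1cc(OCc2ccc(O[Si](C(C)C)(C(C)C)C(C)C)cc2OC)c(CC(=O)OC)c(O[Si](C)(C)C(C)(C)C)c1CCC(C)(C)O | intermediate
20 | methyl [2-[(tert-butyldimethylsilyl)oxy]-4-methoxy-6-({2-methoxy-4-[(triisopropylsilyl)oxy]phenyl}methoxy)-3-{3-methyl-3-[(triethylsilyl)oxy]butyl}phenyl]acetate | COc1cc(OCc2ccc(O[Si](C(C)C)(C(C)C)C(C)C)cc2OC)c(CC(=O)OC)c(O[Si](C)(C)C(C)(C)C)c1CCC(C)(C)O[Si](CC)(CC)CC | intermediate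
21 | methyl 2-diazo-2-[2-[(tert-butyldimethylsilyl)oxy]-4-methoxy-6-({2-methoxy-4-[(triisopropylsilyl)oxy]phenyl}methoxy)-3-{3-methyl-3-[(triethylsilyl)oxy]butyl}phenyl]acetate | COc1cc(OCc2ccc(O[Si](C(C)C)(C(C)C)C(C)C)cc2OC)c(C(=[N+]=[N-])C(=O)OC)c(O[Si](C)(C)C(C)(C)C)c1CCC(C)(C)O[Si](CC)(CC)CC | intermediate
22 | methyl cis-4-[(tert-butyldimethylsilyl)oxy]-6-methoxy-2-{2-methoxy-4-[(triisopropylsilyl)oxy]phenyl}-5-{3-methyl-3-[(triethylsilyl)oxy]butyl}-2,3-dihydro-1-benzofuran-3-carboxylate (racemic; one enantiomer drawn) | COC(=O)[C@@H]1[C@H](c2ccc(O[Si](C(C)C)(C(C)C)C(C)C)cc2OC)Oc2cc(OC)c(CCC(C)(C)O[Si](CC)(CC)CC)c(O[Si](C)(C)C(C)(C)C)c21 | intermediate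
23 | methyl 4-[(tert-butyldimethylsilyl)oxy]-6-methoxy-2-{2-methoxy-4-[(triisopropylsilyl)oxy]phenyl}-5-{3-methyl-3-[(triethylsilyl)oxy]butyl}-1-benzofuran-3-carboxylate | COC(=O)c1c(-c2ccc(O[Si](C(C)C)(C(C)C)C(C)C)cc2OC)oc2cc(OC)c(CCC(C)(C)O[Si](CC)(CC)CC)c(O[Si](C)(C)C(C)(C)C)c12 | intermediate
24 | (4-[(tert-butyldimethylsilyl)oxy]-6-methoxy-2-{2-methoxy-4-[(triisopropylsilyl)oxy]phenyl}-5-{3-methyl-3-[(triethylsilyl)oxy]butyl}-1-benzofuran-3-yl)methanol | OCc1c(-c2ccc(O[Si](C(C)C)(C(C)C)C(C)C)cc2OC)oc2cc(OC)c(CCC(C)(C)O[Si](CC)(CC)CC)c(O[Si](C)(C)C(C)(C)C)c12 | intermediate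
25 | 4-[(tert-butyldimethylsilyl)oxy]-6-methoxy-2-{2-methoxy-4-[(triisopropylsilyl)oxy]phenyl}-5-{3-methyl-3-[(triethylsilyl)oxy]butyl}-1-benzofuran-3-carbaldehyde | O=Cc1c(-c2ccc(O[Si](C(C)C)(C(C)C)C(C)C)cc2OC)oc2cc(OC)c(CCC(C)(C)O[Si](CC)(CC)CC)c(O[Si](C)(C)C(C)(C)C)c12 | intermediate
26 | 4-hydroxy-2-(4-hydroxy-2-methoxyphenyl)-5-(3-hydroxy-3-methylbutyl)-6-methoxy-1-benzofuran-3-carbaldehyde (the ebenfuran target) | COc1cc(O)ccc1-c1oc2cc(OC)c(CCC(C)(C)O)c(O)c2c1C=O | target

## Step count and risks

Total step count: 19 (two steps to ring B alcohol 11, seventeen in the main line). Longest linear sequence: 17 steps, from 1 to 26 through steps 1 to 4 and 7 to 19.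

**Step 15 (key step).** Three processes could defeat the insertion. The carbenoid could be lost to bimolecular dimerisation. Hydride could be transferred from the very electron-rich benzylic position without the C–C bond closing, so that the ether fragments. The two ortho substituents could also shield the diazo carbon so that decomposition is slow and incomplete. The fallback makes the same C2–C3 bond by acyl transfer. It sets out from 20. DDQ in wet CH2Cl2 would cleave the dialkoxybenzyl ether oxidatively to methyl [2-[(tert-butyldimethylsilyl)oxy]-6-hydroxy-4-methoxy-3-{3-methyl-3-[(triethylsilyl)oxy]butyl}phenyl]acetate F1 and return aldehyde 10. NaClO2, NaH2PO4 and 2-methylbut-2-ene would oxidise 10 to 2-methoxy-4-[(triisopropylsilyl)oxy]benzoic acid F2. Carbodiimide esterification (EDC·HCl, DMAP) of F1 with F2 would give 3-[(tert-butyldimethylsilyl)oxy]-5-methoxy-2-(2-methoxy-2-oxoethyl)-4-{3-methyl-3-[(triethylsilyl)oxy]butyl}phenyl 2-methoxy-4-[(triisopropylsilyl)oxy]benzoate F3. LiN(SiMe3)2 at −78 °C would move the aroyl group from oxygen to the enolate carbon in an intramolecular Claisen condensation, giving methyl 2-[2-[(tert-butyldimethylsilyl)oxy]-6-hydroxy-4-methoxy-3-{3-methyl-3-[(triethylsilyl)oxy]butyl}phenyl]-3-{2-methoxy-4-[(triisopropylsilyl)oxy]phenyl}-3-oxopropanoate F4. Pyridinium p-toluenesulfonate in toluene would then close O1–C2 with loss of water, and the route is rejoined at 23.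

**Step 4.** The ortho-dienone could tautomerise before the Cope shift, which would leave the inverted allyl group on the wrong carbon. Thermal silyl transfer between the two ortho oxygens could also scramble their differentiation. The fallback places the chain by an ortho-Claisen shift at much lower temperature and silylates last. It sets out from 2 and 11. A Mitsunobu reaction (PPh3, DIAD) would give 2-hydroxy-4-methoxy-6-({2-methoxy-4-[(triisopropylsilyl)oxy]phenyl}methoxy)benzaldehyde F5. Alkylation with 3-chloro-3-methylbut-1-yne (the chloride of 2-methylbut-3-yn-2-ol; K2CO3, KI, CuI cat., acetone) would give 4-methoxy-2-({2-methoxy-4-[(triisopropylsilyl)oxy]phenyl}methoxy)-6-[(2-methylbut-3-yn-2-yl)oxy]benzaldehyde F6. Semi-hydrogenation (H2, Pd/CaCO3 poisoned with Pb(OAc)2, quinoline) would give 4-methoxy-2-({2-methoxy-4-[(triisopropylsilyl)oxy]phenyl}methoxy)-6-[(2-methylbut-3-en-2-yl)oxy]benzaldehyde F7. Heating in toluene at about 120 °C would shift the allyl unit to the only free ortho carbon and give 2-hydroxy-4-methoxy-6-({2-methoxy-4-[(triisopropylsilyl)oxy]phenyl}methoxy)-3-(3-methylbut-2-en-1-yl)benzaldehyde F8. Silylation of this phenol with t-BuMe2SiOTf and 2,6-lutidine rejoins the route at 12.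

**Step 14.** The enolate of a di-ortho-substituted arylacetate cannot become coplanar with ring A, so deprotonation and diazo transfer may be slow. Prolonged exposure to the amidine could then erode the aryl silyl ethers. The fallback is a deformylative diazo transfer and sets out from 20. LiN(SiMe3)2 followed by 2,2,2-trifluoroethyl formate would give methyl 2-[2-[(tert-butyldimethylsilyl)oxy]-4-methoxy-6-({2-methoxy-4-[(triisopropylsilyl)oxy]phenyl}methoxy)-3-{3-methyl-3-[(triethylsilyl)oxy]butyl}phenyl]-3-oxopropanoate F9. This far more acidic compound should take up the diazo group from 4-acetamidobenzenesulfonyl azide with Et3N and lose the formyl group, rejoining the route at 21.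

**Step 1.** Over-methylation and imperfect discrimination between the three hydroxyls could lower the throughput of 2. The fallback replaces selective alkylation by selective dealkylation and sets out from 1. Exhaustive methylation (excess Me2SO4, K2CO3, acetone, reflux) would give 2,4,6-trimethoxybenzaldehyde F10. Excess AlCl3 in CH2Cl2 would then remove only the two methyl groups ortho to the formyl group, under chelation control, and return the route to 2.

**Step 16.** Oxidation could spread to the other benzylic methylene of ring A or to the electron-rich rings before dehydrogenation is complete. The fallback introduces the double bond by selenoxide elimination and sets out from 22. Deprotonation at C3 with LiN(SiMe3)2 at −78 °C and trapping with PhSeCl on the face away from the C2 aryl group would give methyl 4-[(tert-butyldimethylsilyl)oxy]-6-methoxy-2-{2-methoxy-4-[(triisopropylsilyl)oxy]phenyl}-5-{3-methyl-3-[(triethylsilyl)oxy]butyl}-3-(phenylselanyl)-2,3-dihydro-1-benzofuran-3-carboxylate F11. Oxidation with H2O2 at 0 °C and syn-elimination towards the C2 hydrogen would rejoin the route at 23.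

## Further compounds

F1 | step 15 | methyl [2-[(tert-butyldimethylsilyl)oxy]-6-hydroxy-4-methoxy-3-{3-methyl-3-[(triethylsilyl)oxy]butyl}phenyl]acetate | COc1cc(O)c(CC(=O)OC)c(O[Si](C)(C)C(C)(C)C)c1CCC(C)(C)O[Si](CC)(CC)CC
F2 | step 15 | 2-methoxy-4-[(triisopropylsilyl)oxy]benzoic acid | COc1cc(O[Si](C(C)C)(C(C)C)C(C)C)ccc1C(=O)O
F3 | step 15 | 3-[(tert-butyldimethylsilyl)oxy]-5-methoxy-2-(2-methoxy-2-oxoethyl)-4-{3-methyl-3-[(triethylsilyl)oxy]butyl}phenyl 2-methoxy-4-[(triisopropylsilyl)oxy]benzoate | COc1cc(OC(=O)c2ccc(O[Si](C(C)C)(C(C)C)C(C)C)cc2OC)c(CC(=O)OC)c(O[Si](C)(C)C(C)(C)C)c1CCC(C)(C)O[Si](CC)(CC)CC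
F4 | step 15 | methyl 2-[2-[(tert-butyldimethylsilyl)oxy]-6-hydroxy-4-methoxy-3-{3-methyl-3-[(triethylsilyl)oxy]butyl}phenyl]-3-{2-methoxy-4-[(triisopropylsilyl)oxy]phenyl}-3-oxopropanoate (racemic) | COc1cc(O)c(C(C(=O)OC)C(=O)c2ccc(O[Si](C(C)C)(C(C)C)C(C)C)cc2OC)c(O[Si](C)(C)C(C)(C)C)c1CCC(C)(C)O[Si](CC)(CC)CC
F5 | step 4 | 2-hydroxy-4-methoxy-6-({2-methoxy-4-[(triisopropylsilyl)oxy]phenyl}methoxy)benzaldehyde | COc1cc(O)c(C=O)c(OCc2ccc(O[Si](C(C)C)(C(C)C)C(C)C)cc2OC)c1
F6 | step 4 | 4-methoxy-2-({2-methoxy-4-[(triisopropylsilyl)oxy]phenyl}methoxy)-6-[(2-methylbut-3-yn-2-yl)oxy]benzaldehyde | COc1cc(OC(C)(C)C#C)c(C=O)c(OCc2ccc(O[Si](C(C)C)(C(C)C)C(C)C)cc2OC)c1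
F7 | step 4 | 4-methoxy-2-({2-methoxy-4-[(triisopropylsilyl)oxy]phenyl}methoxy)-6-[(2-methylbut-3-en-2-yl)oxy]benzaldehyde | COc1cc(OC(C)(C)C=C)c(C=O)c(OCc2ccc(O[Si](C(C)C)(C(C)C)C(C)C)cc2OC)c1
F8 | step 4 | 2-hydroxy-4-methoxy-6-({2-methoxy-4-[(triisopropylsilyl)oxy]phenyl}methoxy)-3-(3-methylbut-2-en-1-yl)benzaldehyde | COc1cc(OCc2ccc(O[Si](C(C)C)(C(C)C)C(C)C)cc2OC)c(C=O)c(O)c1CC=C(C)C
F9 | step 14 | methyl 2-[2-[(tert-butyldimethylsilyl)oxy]-4-methoxy-6-({2-methoxy-4-[(triisopropylsilyl)oxy]phenyl}methoxy)-3-{3-methyl-3-[(triethylsilyl)oxy]butyl}phenyl]-3-oxopropanoate (racemic) | COc1cc(OCc2ccc(O[Si](C(C)C)(C(C)C)C(C)C)cc2OC)c(C(C=O)C(=O)OC)c(O[Si](C)(C)C(C)(C)C)c1CCC(C)(C)O[Si](CC)(CC)CC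
F10 | step 1 | 2,4,6-trimethoxybenzaldehyde | COc1cc(OC)c(C=O)c(OC)c1
F11 | step 16 | methyl 4-[(tert-butyldimethylsilyl)oxy]-6-methoxy-2-{2-methoxy-4-[(triisopropylsilyl)oxy]phenyl}-5-{3-methyl-3-[(triethylsilyl)oxy]butyl}-3-(phenylselanyl)-2,3-dihydro-1-benzofuran-3-carboxylate (racemic; phenylselanyl trans to the C2 aryl group) | COC(=O)[C@]1([Se]c2ccccc2)[C@H](c2ccc(O[Si](C(C)C)(C(C)C)C(C)C)cc2OC)Oc2cc(OC)c(CCC(C)(C)O[Si](CC)(CC)CC)c(O[Si](C)(C)C(C)(C)C)c21
A1 | alternative 1 | methyl 2-[4-(benzyloxy)-2-methoxyphenyl]-6-methoxy-4-{[(trifluoromethyl)sulfonyl]oxy}-5-(trimethylsilyl)-1-benzofuran-3-carboxylate | COC(=O)c1c(-c2ccc(OCc3ccccc3)cc2OC)oc2cc(OC)c([Si](C)(C)C)c(OS(=O)(=O)C(F)(F)F)c12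
A2 | alternative 1 | methyl 2-[4-(benzyloxy)-2-methoxyphenyl]-6-methoxy-4,5-didehydro-1-benzofuran-3-carboxylate | COC(=O)C1=C(c2ccc(OCc3ccccc3)cc2OC)OC2=C1C#CC(OC)=C2
A3 | alternative 1 | methyl 2-[4-(benzyloxy)-2-methoxyphenyl]-5-formyl-4-hydroxy-6-methoxy-1-benzofuran-3-carboxylate | COC(=O)c1c(-c2ccc(OCc3ccccc3)cc2OC)oc2cc(OC)c(C=O)c(O)c12
A4 | alternative 2 | 3-(benzyloxy)phenyl 4-(benzyloxy)-5-(3-hydroxy-3-methylbutyl)-6-methoxy-1-benzofuran-3-carboxylate | O=C(Oc1cccc(OCc2ccccc2)c1)c1coc2cc(OC)c(CCC(C)(C)O)c(OCc3ccccc3)c12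
A5 | alternative 2 | 3,7-bis(benzyloxy)-8-(3-hydroxy-3-methylbutyl)-9-methoxy-6H-benzofuro[3,2-c]chromen-6-one | O=C1Oc2cc(OCc3ccccc3)ccc2-c2oc3cc(OC)c(CCC(C)(C)O)c(OCc4ccccc4)c3c21
A6 | alternative 3 | 1-[4-(benzyloxy)-2-methoxyphenyl]-2-diazoethan-1-one | COc1cc(OCc2ccccc2)ccc1C(=O)C=[N+]=[N-]
A7 | alternative 3 | 4-[2-(benzyloxy)-3-formyl-4-hydroxy-6-methoxyphenyl]-2-methylbutan-2-yl acetate | CC(=O)OC(C)(C)CCc1c(OC)cc(O)c(C=O)c1OCc1ccccc1
A8 | alternative 3 | 4-{4-(benzyloxy)-2-[4-(benzyloxy)-2-methoxyphenyl]-3-formyl-6-methoxy-1-benzofuran-5-yl}-2-methylbutan-2-yl acetate | O=Cc1c(-c2ccc(OCc3ccccc3)cc2OC)oc2cc(OC)c(CCC(C)(C)OC(C)=O)c(OCc3ccccc3)c12
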